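Amounts first: the flask holds 0.20 M of substrate and 5.00 equiv of second nucleophile, and the held gas offers a saturation concentration of 13 mM.

    substrate → intermediate (k1 = 0.0103 s⁻¹)
    first nucleophile + intermediate → target (k2 = 28.9 M⁻¹ s⁻¹)
    second nucleophile + intermediate → other capture product (k3 = 0.0186 M⁻¹ s⁻¹)
    intermediate → solvolysis product (k4 = 0.360 s⁻¹)
    gas ⇌ first nucleophile, rate k5*(csat - [first nucleophile]) (k5 = 0.208 s⁻¹, csat = 13 mM)
    second nucleophile + target ⇌ idle adduct, settled at all times (K6 = 0.899 M⁻¹)

substrate 0.20 M; second nucleophile 5.00 equiv; gas 13 mM (held); time 2.5 min

- for target the idle adduct is counted in
- at the start none of first nucleophile is dissolved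
- run time (flask): 2.5 min

1. amount of target and idle adduct together at 2.5 min, in percent of the substrate charged
2. the change that raises the amount of target and idle adduct together at 2.5 min, in percent of the substrate charged most ("none" if none brings more than 2 percentage points) (Friday's / Wednesday's / Monday's / none)
3. amount of target and idle adduct together at 2.5 min, in percent of the substrate charged, after Friday's

- Friday's: doubling the saturation concentration of gas, all else as stated
- Wednesday's: doubling the amount of second nucleophile, all else as stated
- Monday's: doubling the transfer coefficient of step 5, all else as stated

Intermediate is the branch point. Capture by first nucleophile is pseudo-first-order, with its rate constant times c(first nucleophile) standing against the solvolysis constant. The saturation capture share, the fraction of intermediate that first nucleophile takes from solvolysis with the solution at saturation, is 51.1%. Second nucleophile is a slower exit than solvolysis: its half-life for intermediate is 0.62 min, against 1.9 s. Idle adduct is counted with target.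

At the very start, the flask has no dissolved first nucleophile, so the first intermediate has solvolysis and second nucleophile as its exits. Gas transfer has a half-life of 3.33 s, shorter than the 1.1 min of substrate, so this lag is brief.

In the middle, intermediate lives for seconds and passes on what substrate feeds it. This reckoning puts dissolved first nucleophile below saturation by roughly the saturation capture share times the feed over the transfer coefficient. In powers of ten, substrate falls by 0.671 decades by the asked time, leaving 21.3%. In this reckoning the gap narrows as the feed decays:

| Time | Substrate left | c(first nucleophile), reckoned |
|---|---|---|
| 0.250 min | 85.7% | 8.67 mM |
| 1.25 min | 46.2% | 10.7 mM |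
| 2.5 min | 21.3% | 11.9 mM |

At the end, the reckoning takes the midpoint of the turnover as typical. There c(first nucleophile) is 9.93 mM and the local share is 44.4%. Multiplied by the turnover, this gives 34.9%, with the lag not subtracted. This reckoning picks Friday's, which raises the share itself, whereas faster transfer narrows a gap below an unchanged saturation.

The forecast gives 33.5%, lower than this reckoning. It names Friday's at 48%, a rise it calls “well beyond what faster transfer can do”.

The simulated flask stands at 33.8%. Friday's gains 14 percentage points and reaches 48.3%, Monday's gains 2.6 points, and Wednesday's changes it by −0.8 points.

Solvolysis is the main reason for the shortfall in the flask: with that step removed, the flask reaches 71.8% instead of 33.8%. The saturation capture share times the turnover gives 40.2% for this flask, above its simulated value. In Friday's flask, the doubled saturation lifts the share to 67.6%, the same product becomes 53.2%, and that flask stands at 48.3%.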